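**Retrosynthetic overview**

1. Target ⇒ two molecules of one silyl-protected monomer 22. The C1–C13′ bond comes from a deoxygenative allyl-radical conjugate addition of the C1 allylic alcohol of one molecule to the α-methylene lactone of the other (new step), followed by desilylation.
2. Monomer 22 ⇒ α-methylenation of lactone 19, whose ten-membered ring is closed at C1–C10 by an intramolecular Nozaki–Hiyama–Kishi (NHK) coupling.
3. Seco-aldehyde 18 ⇒ Z-iodoalkene (C9=C10) by iodoethylidene Wittig reaction; C5–C6 by intermolecular NHK coupling of lactone aldehyde 5 with Z-alkenyl iodide 12 (from carbocupration of propyne).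
4. Lactone aldehyde 5 ⇒ (S)-proline cross-aldol of methyl 4-oxobutanoate with 2,2-dimethoxyacetaldehyde (first stereocentre, C8), then lactonisation and epimerisation to the trans γ-lactone.
5. Ring order: γ-lactone (step 1), ten-membered carbocycle (step 7), dimer (step 9).

Assumption: the SMILES is taken literally (all four ring alkenes Z, ring carbons cis); atom labels C1–C15 follow germacrane numbering of each half, with primed labels for the half whose lactone is saturated.

**Route**

Step 1
Reactants: 1 methyl 4-oxobutanoate; 2 2,2-dimethoxyacetaldehyde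
Product: 5 (2R,3R)-2-(dimethoxymethyl)-5-oxooxolane-3-carbaldehyde, via anti-aldol hydroxy ester 3 (not isolated), via cis-lactone aldehyde 4 (not isolated)
Conditions: (S)-proline (20 mol %), DMF, 4 °C, slow addition of 1 to 2 (2 equiv); then PPTS (10 mol %), CH2Cl2, rt; then DBU (0.3 equiv), 0 °C
Reagents that add atoms: none
Why: Proline-catalysed direct cross-aldol (enamine catalysis): the E-enamine of 1 attacks the Re face of non-enolisable 2 through the acid-directed chair transition state and sets C8 in anti-aldol 3; acid closes the γ-lactone and DBU epimerises the aldehyde α-carbon (C7) to the more stable trans lactone.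

Step 2
Reactants: 6 (3-bromopropoxy)(tert-butyl)dimethylsilane; 7 propyne
Product: 12 (4Z)-5-iodo-4-methylpent-4-en-1-ol, via Grignard reagent 8 (not isolated), via alkylcopper 9 (not isolated), via Z-alkenylcopper 10 (not isolated), via silyl-protected Z-iodide 11 (not isolated)
Conditions: Mg, Et2O; CuBr·SMe2, Me2S/Et2O, −45 °C; propyne (excess), −25 °C; I2, −50 → 0 °C; then HCl (cat.), MeOH, rt
Reagents that add atoms: iodine ([I][I])
Why: Normant syn-carbocupration puts the alkyl group on the internal alkyne carbon cis to copper, so iodinolysis with retention gives the Z-iodide (chain cis to iodine); acidic methanol removes the silyl group.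

Step 3
Reactants: 5 (2R,3R)-2-(dimethoxymethyl)-5-oxooxolane-3-carbaldehyde; 12 (4Z)-5-iodo-4-methylpent-4-en-1-ol
Product: 13 (4S,5R)-5-(dimethoxymethyl)-4-[(1R,2Z)-1,6-dihydroxy-3-methylhex-2-en-1-yl]oxolan-2-one
Conditions: CrCl2 (4 equiv), NiCl2 (2 mol %), DMSO, rt
Reagents that add atoms: none
Why: Nozaki–Hiyama–Kishi coupling is selective for the aldehyde over lactone, acetal and free hydroxyl and keeps the alkene geometry; Felkin–Anh attack anti to the larger ring carbon C8 of the α-branched aldehyde gives the (6R) alcohol (C6–O syn to C11).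

Step 4
Reactants: 13 (4S,5R)-5-(dimethoxymethyl)-4-[(1R,2Z)-1,6-dihydroxy-3-methylhex-2-en-1-yl]oxolan-2-one
Product: 16 (2R,3R)-3-[(1R,2Z)-3-methyl-1,6-bis(triethylsilyloxy)hex-2-en-1-yl]-5-oxooxolane-2-carbaldehyde, via bis-silyl acetal 14 (not isolated), via lutidinium salt 15 (not isolated)
Conditions: Et3SiOTf (4 equiv), 2,6-lutidine (6 equiv), CH2Cl2, −40 → 0 °C; then H2O, rt
Reagents that add atoms: triethylsilyl trifluoromethanesulfonate (CC[Si](CC)(CC)OS(=O)(=O)C(F)(F)F); water (O)
Why: Silyl triflate with 2,6-lutidine silylates both hydroxyls and converts the dimethyl acetal into a pyridinium N,O-acetal salt that water hydrolyses to the aldehyde without Brønsted acid (Fujioka–Kita-type acetal cleavage), so the allylic silyl ether and all stereocentres are untouched.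

Step 5
Reactants: 16 (2R,3R)-3-[(1R,2Z)-3-methyl-1,6-bis(triethylsilyloxy)hex-2-en-1-yl]-5-oxooxolane-2-carbaldehyde
Product: 17 (4R,5R)-5-[(1Z)-2-iodoprop-1-en-1-yl]-4-[(1R,2Z)-3-methyl-1,6-bis(triethylsilyloxy)hex-2-en-1-yl]oxolan-2-one
Conditions: [Ph3PEt]I, n-BuLi, THF; I2, −78 °C; NaN(SiMe3)2, −78 → −20 °C; then 16, −78 °C
Reagents that add atoms: ethyltriphenylphosphonium iodide (CC[P+](c1ccccc1)(c1ccccc1)c1ccccc1.[I-]); iodine ([I][I])
Why: Stork–Zhao-type Wittig reaction of the non-stabilised α-iodo ylide goes through the kinetic cis-oxaphosphetane and gives the Z-2-iodoalkene (C8 cis to iodine); at −78 °C the α-acyloxy aldehyde does not epimerise.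

Step 6
Reactants: 17 (4R,5R)-5-[(1Z)-2-iodoprop-1-en-1-yl]-4-[(1R,2Z)-3-methyl-1,6-bis(triethylsilyloxy)hex-2-en-1-yl]oxolan-2-one
Product: 18 (4Z,6R)-6-{(2R,3R)-2-[(1Z)-2-iodoprop-1-en-1-yl]-5-oxooxolan-3-yl}-4-methyl-6-(triethylsilyloxy)hex-4-enal
Conditions: (COCl)2, DMSO, CH2Cl2, −78 → −30 °C; Et3N, −78 → 0 °C
Reagents that add atoms: none
Why: Under Swern conditions a primary triethylsilyl ether is desilylated and oxidised directly to the aldehyde by the chlorosulfonium salt, while the hindered secondary allylic silyl ether survives.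

Step 7
Reactants: 18 (4Z,6R)-6-{(2R,3R)-2-[(1Z)-2-iodoprop-1-en-1-yl]-5-oxooxolan-3-yl}-4-methyl-6-(triethylsilyloxy)hex-4-enal
Product: 19 (3aR,4R,5Z,9S,10Z,11aS)-9-hydroxy-6,10-dimethyl-4-(triethylsilyloxy)-3a,4,7,8,9,11a-hexahydrocyclodeca[b]furan-2(3H)-one
Conditions: CrCl2 (10 equiv), NiCl2 (0.1 equiv), DMSO/THF 3:1, 2 mM, rt, slow addition
Reagents that add atoms: none
Why: Intramolecular Nozaki–Hiyama–Kishi reaction: the alkenylchromium adds to the C1 aldehyde with retention of the Z geometry, the two Z-alkenes and the trans lactone hold the chain ends close, and the transition state with both allylic ring bonds on one face of the C9=C10 plane, H1 in that plane (allylic strain) and the chromium alkoxide on the outer face gives the (1S) alcohol.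

Step 8
Reactants: 19 (3aR,4R,5Z,9S,10Z,11aS)-9-hydroxy-6,10-dimethyl-4-(triethylsilyloxy)-3a,4,7,8,9,11a-hexahydrocyclodeca[b]furan-2(3H)-one
Product: 22 (3aR,4R,5Z,9S,10Z,11aS)-9-hydroxy-6,10-dimethyl-3-methylidene-4-(triethylsilyloxy)-3a,4,7,8,9,11a-hexahydrocyclodeca[b]furan-2(3H)-one, via Mannich base 20 (not isolated), via trimethylammonium iodide 21 (not isolated)
Conditions: LiN(iPr)2 (2.5 equiv), THF, −78 °C; CH2=NMe2 iodide, −78 °C → rt; then MeI, THF/MeOH, rt; then aq. NaHCO3, rt
Reagents that add atoms: N,N-dimethylmethyleneiminium iodide, Eschenmoser's salt (C=[N+](C)C.[I-])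
Why: Eschenmoser α-methylenation: the lactone enolate (C11 is the only enolisable position; the C1 alkoxide is tolerated as the dianion) undergoes a Mannich reaction, and quaternisation followed by mild-base elimination gives the exocyclic methylene without touching any stereocentre.

Step 9
Reactants: 22 (3aR,4R,5Z,9S,10Z,11aS)-9-hydroxy-6,10-dimethyl-3-methylidene-4-(triethylsilyloxy)-3a,4,7,8,9,11a-hexahydrocyclodeca[b]furan-2(3H)-one (two molecules: about one third is activated as radical precursor, the rest is the acceptor and the excess is recovered)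
Product: 24 6,6′-bis-O-triethylsilyl ether of the target, via benzoxazoline adduct 23 (not isolated)
Conditions: 5,7-di-tert-butyl-3-phenylbenzoxazolium tetrafluoroborate (0.30 equiv), pyridine (0.33 equiv), MTBE, rt; then 4CzIPN (2 mol %), 2,4,6-collidine (10 mol %), DMSO/MTBE (0.3 M), 450 nm LEDs, rt
Reagents that add atoms: none
Why: Proposed new method: the only free hydroxyl of 22 (C1) condenses with the benzoxazolium salt, and one-electron oxidation of adduct 23 by excited 4CzIPN, loss of the acetal proton and β-scission (driven by the benzoxazolone C=O) give the C1–C10–C9 allyl radical, which adds to the exocyclic methylene C13′ of a second molecule of 22; the tertiary α-lactone radical is then reduced by the photocatalyst radical anion to the enolate and protonated, so the step is redox-neutral and metal-free. Bonding at C1 and not C9 is expected because C9 adjoins the branched ring-fusion carbon C8 with its electron-withdrawing lactone oxygen; attack on the convex face of the Z-allyl unit (both allylic ring bonds C1–C2 and C8–C7 lie on the other face, H1 stays in the alkene plane) places the new C–C bond where the C–O bond was, giving (1R), and protonation at C11′ gives the more stable lactone with C13′ trans to C6′, (11′R). The closest known reaction type is the photoredox deoxygenative Giese addition of benzoxazolium-activated alcohols to acrylates, which has not been shown for secondary allylic alcohols, unsymmetrical allyl radicals or the homodimerisation of an α-methylene lactone.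

Step 10
Reactants: 24 6,6′-bis-O-triethylsilyl ether of the target
Product: 25 CNP0307352.3 (target)
Conditions: HF·pyridine, pyridine, THF, 0 °C
Reagents that add atoms: none
Why: Buffered fluoride desilylation removes both secondary triethylsilyl ethers without base, so no stereocentre is touched and the 8,12-lactones cannot translactonise to the free C6 hydroxyls.

**Compound list**

1 | methyl 4-oxobutanoate | O=CCCC(=O)OC | starting material
2 | 2,2-dimethoxyacetaldehyde | COC(OC)C=O | starting material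
3 | methyl (3S,4R)-3-formyl-4-hydroxy-5,5-dimethoxypentanoate (anti-aldol) | COC(=O)C[C@H](C=O)[C@@H](O)C(OC)OC | intermediate
4 | (2R,3S)-2-(dimethoxymethyl)-5-oxooxolane-3-carbaldehyde (cis lactone) | O=C[C@H]1CC(=O)O[C@H]1C(OC)OC | intermediate
5 | (2R,3R)-2-(dimethoxymethyl)-5-oxooxolane-3-carbaldehyde (trans lactone) | O=C[C@@H]1CC(=O)O[C@H]1C(OC)OC | intermediate
6 | (3-bromopropoxy)(tert-butyl)dimethylsilane | CC(C)(C)[Si](C)(C)OCCCBr | starting material
7 | propyne | CC#C | starting material
8 | [3-(tert-butyldimethylsilyloxy)propyl]magnesium bromide | CC(C)(C)[Si](C)(C)OCCC[Mg]Br | intermediate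
9 | [3-(tert-butyldimethylsilyloxy)propyl]copper | CC(C)(C)[Si](C)(C)OCCC[Cu] | intermediate
10 | [(1Z)-5-(tert-butyldimethylsilyloxy)-2-methylpent-1-en-1-yl]copper | CC(C)(C)[Si](C)(C)OCCC/C(C)=C\[Cu] | intermediate
11 | tert-butyl{[(4Z)-5-iodo-4-methylpent-4-en-1-yl]oxy}dimethylsilane | CC(C)(C)[Si](C)(C)OCCC/C(C)=C\I | intermediate
12 | (4Z)-5-iodo-4-methylpent-4-en-1-ol | OCCC/C(C)=C\I | intermediate
13 | (4S,5R)-5-(dimethoxymethyl)-4-[(1R,2Z)-1,6-dihydroxy-3-methylhex-2-en-1-yl]oxolan-2-one | OCCC/C(C)=C\[C@@H](O)[C@@H]1CC(=O)O[C@H]1C(OC)OC | intermediate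
14 | (4R,5R)-5-(dimethoxymethyl)-4-[(1R,2Z)-3-methyl-1,6-bis(triethylsilyloxy)hex-2-en-1-yl]oxolan-2-one | CC[Si](CC)(CC)OCCC/C(C)=C\[C@@H](O[Si](CC)(CC)CC)[C@@H]1CC(=O)O[C@H]1C(OC)OC | intermediate
15 | 1-{methoxy[(2R,3R)-3-((1R,2Z)-3-methyl-1,6-bis(triethylsilyloxy)hex-2-en-1-yl)-5-oxooxolan-2-yl]methyl}-2,6-dimethylpyridinium triflate (both epimers at the N,O-acetal carbon) | CC[Si](CC)(CC)OCCC/C(C)=C\[C@@H](O[Si](CC)(CC)CC)[C@@H]1CC(=O)O[C@H]1C(OC)[n+]1c(C)cccc1C.[O-]S(=O)(=O)C(F)(F)F | intermediate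
16 | (2R,3R)-3-[(1R,2Z)-3-methyl-1,6-bis(triethylsilyloxy)hex-2-en-1-yl]-5-oxooxolane-2-carbaldehyde | CC[Si](CC)(CC)OCCC/C(C)=C\[C@@H](O[Si](CC)(CC)CC)[C@@H]1CC(=O)O[C@H]1C=O | intermediate
17 | (4R,5R)-5-[(1Z)-2-iodoprop-1-en-1-yl]-4-[(1R,2Z)-3-methyl-1,6-bis(triethylsilyloxy)hex-2-en-1-yl]oxolan-2-one | CC[Si](CC)(CC)OCCC/C(C)=C\[C@@H](O[Si](CC)(CC)CC)[C@@H]1CC(=O)O[C@H]1/C=C(/C)I | intermediate
18 | (4Z,6R)-6-{(2R,3R)-2-[(1Z)-2-iodoprop-1-en-1-yl]-5-oxooxolan-3-yl}-4-methyl-6-(triethylsilyloxy)hex-4-enal | O=CCC/C(C)=C\[C@@H](O[Si](CC)(CC)CC)[C@@H]1CC(=O)O[C@H]1/C=C(/C)I | intermediate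
19 | (3aR,4R,5Z,9S,10Z,11aS)-9-hydroxy-6,10-dimethyl-4-(triethylsilyloxy)-3a,4,7,8,9,11a-hexahydrocyclodeca[b]furan-2(3H)-one | C1C(=O)O[C@H]2/C=C(/C)[C@@H](O)CC/C(C)=C\[C@@H](O[Si](CC)(CC)CC)[C@H]12 | intermediate
20 | 3-[(dimethylamino)methyl] derivative of 19 (C11 not controlled) | CN(C)CC1C(=O)O[C@H]2/C=C(/C)[C@@H](O)CC/C(C)=C\[C@@H](O[Si](CC)(CC)CC)[C@H]12 | intermediate
21 | 3-[(trimethylammonio)methyl] derivative of 19, iodide | C[N+](C)(C)CC1C(=O)O[C@H]2/C=C(/C)[C@@H](O)CC/C(C)=C\[C@@H](O[Si](CC)(CC)CC)[C@H]12.[I-] | intermediate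
22 | (3aR,4R,5Z,9S,10Z,11aS)-9-hydroxy-6,10-dimethyl-3-methylidene-4-(triethylsilyloxy)-3a,4,7,8,9,11a-hexahydrocyclodeca[b]furan-2(3H)-one (6-O-silyl monomer) | C=C1C(=O)O[C@H]2/C=C(/C)[C@@H](O)CC/C(C)=C\[C@@H](O[Si](CC)(CC)CC)[C@H]12 | intermediate
23 | 22 bearing a 5,7-di-tert-butyl-3-phenyl-2,3-dihydro-1,3-benzoxazol-2-yl group on the C1 oxygen (both epimers at the acetal carbon) | C=C1C(=O)O[C@H]2/C=C(/C)[C@@H](OC3Oc4c(cc(cc4N3c3ccccc3)C(C)(C)C)C(C)(C)C)CC/C(C)=C\[C@@H](O[Si](CC)(CC)CC)[C@H]12 | intermediate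
24 | 6,6′-bis-O-triethylsilyl ether of the target (C1–C13′ linked dimer; 1R,6R,7S,8S and 1′S,6′R,7′S,8′S,11′R in the free diol descriptors; all ring alkenes Z) | C=C1C(=O)O[C@H]2/C=C(/C)[C@@H](C[C@H]3C(=O)O[C@H]4/C=C(/C)[C@@H](O)CC/C(C)=C\[C@@H](O[Si](CC)(CC)CC)[C@@H]43)CC/C(C)=C\[C@@H](O[Si](CC)(CC)CC)[C@H]12 | intermediate
25 | CNP0307352.3 (C1–C13′ linked germacranolide dimer; 1R,6R,7S,8S and 1′S,6′R,7′S,8′S,11′R; all ring alkenes Z) | C=C1C(=O)O[C@H]2/C=C(/C)[C@@H](C[C@H]3C(=O)O[C@H]4/C=C(/C)[C@@H](O)CC/C(C)=C\[C@@H](O)[C@@H]43)CC/C(C)=C\[C@@H](O)[C@H]12 | target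

**Step count and risks**

Total step count: 10. Longest linear sequence: 9 steps (1, 3–10); step 2 is a one-step side branch.

The three steps most likely to fail:

Step 9 (the proposed new dimerisation). It can fail through allyl-radical self-coupling, attack at C9, the wrong face at C1, or oligomerisation of the product. The fallback uses known radical chain chemistry and sets out from 22. Appel bromination (CBr4, PPh3, CH2Cl2, 0 °C) converts the C1 alcohol into the allylic bromide F1. F1 is then added slowly, with (Me3Si)3SiH and AIBN in benzene at 80 °C, to a threefold excess of 22 as acceptor. This classical silane-mediated Giese addition of a halide-derived radical to the α-methylene lactone gives the same silylated dimer, so the route is rejoined at 24.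

Step 7 (ring closure to the ten-membered carbocycle and the C1 configuration). If the NHK macrocyclisation oligomerises or gives the wrong C1 epimer, the fallback sets out from 18. Pinnick oxidation (NaClO2, NaH2PO4, 2-methyl-2-butene) gives the carboxylic acid F2. 2,2′-Dipyridyl disulfide and PPh3 convert it into the 2-pyridyl thioester F3. A nickel/zirconium-mediated intramolecular alkenyl iodide–thioester ketone coupling (NiBr2(dtbbpy), Cp2ZrCl2, Zn, DMI, high dilution) closes the ring to the Z-enone F4. Reduction with (R)-2-methyl-CBS-oxazaborolidine and catecholborane (alkenyl as the large group) then sets (1S) under catalyst control and comes back to the route at 19.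

Step 3 (substrate-controlled C6 configuration). If the Felkin–Anh preference is low, the fallback sets out from 5. The same coupling with 12 is run, and the C6-epimeric mixture is oxidised without separation with MnO2 (CH2Cl2, rt; selective for the allylic hydroxyl over the primary one) to the Z-enone F5. Catalyst-controlled reduction with (R)-2-methyl-CBS-oxazaborolidine and catecholborane (alkenyl as the large group) then gives the (6R) alcohol and comes back to the route at 13.

Further compounds
F1 | step 9 | (3aR,4R,5Z,9R,10Z,11aS)-9-bromo-6,10-dimethyl-3-methylidene-4-(triethylsilyloxy)-3a,4,7,8,9,11a-hexahydrocyclodeca[b]furan-2(3H)-one | C=C1C(=O)O[C@H]2/C=C(/C)[C@H](Br)CC/C(C)=C\[C@@H](O[Si](CC)(CC)CC)[C@H]12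
F2 | step 7 | (4Z,6R)-6-{(2R,3R)-2-[(1Z)-2-iodoprop-1-en-1-yl]-5-oxooxolan-3-yl}-4-methyl-6-(triethylsilyloxy)hex-4-enoic acid | OC(=O)CC/C(C)=C\[C@@H](O[Si](CC)(CC)CC)[C@@H]1CC(=O)O[C@H]1/C=C(/C)I
F3 | step 7 | S-pyridin-2-yl (4Z,6R)-6-{(2R,3R)-2-[(1Z)-2-iodoprop-1-en-1-yl]-5-oxooxolan-3-yl}-4-methyl-6-(triethylsilyloxy)hex-4-enethioate | O=C(CC/C(C)=C\[C@@H](O[Si](CC)(CC)CC)[C@@H]1CC(=O)O[C@H]1/C=C(/C)I)Sc1ccccn1
F4 | step 7 | (3aR,4R,5Z,10Z,11aS)-6,10-dimethyl-4-(triethylsilyloxy)-3a,4,7,8-tetrahydrocyclodeca[b]furan-2,9(3H,11aH)-dione | C1C(=O)O[C@H]2/C=C(/C)C(=O)CC/C(C)=C\[C@@H](O[Si](CC)(CC)CC)[C@H]12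
F5 | step 3 | (4R,5R)-5-(dimethoxymethyl)-4-[(2Z)-6-hydroxy-3-methylhex-2-enoyl]oxolan-2-one | OCCC/C(C)=C\C(=O)[C@@H]1CC(=O)O[C@H]1C(OC)OC
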